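## Retrosynthetic overview

1. The last two disconnections are the 22 O-alkyl bonds (13 OMe, 9 OEt; BBr3) and the diaryl ether between C1 of ring D and C4 of ring C (Chan–Lam coupling of ring D phenol 25 with ring C boronic acid 46).
2. The plan rests on this feature: in each biaryl (E–F twice, B–B') the outer ring is a 1,3,5-trioxygenated benzene whose C1 carries the inner ring between the oxygenated carbons C2 and C6, so the aryl–aryl bond has four ortho oxygens. That ring is grown on an aryl siloxyalkyne with 3-ethoxycyclobut-2-en-1-one (new bonds C1–C6 and C2–C3 of ring F) instead of being coupled on.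
3. Ring D comes from 2,6-dichloro-1,4-benzoquinone: two ring E phenols 21 displace the chlorides, and reduction plus mono-methylation leave free only the hydroxyl at C1 between the two aryloxy groups.
4. In the left fragment, rings B and C are joined by Ullmann coupling before ring B is formylated; the same alkyne and benzannulation sequence grows ring B'; ring A is added by a second Ullmann coupling; the one unhindered C–H (C4 of ring C) is borylated.
5. Rings are constructed in the order F (step 7), then B' (step 17); rings A, B, C, D and E are bought as benzene or quinone rings.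

Key step: step 7

Remark: the target has no stereocentre and no stereogenic biaryl axis (rings F and B' are symmetric about the axis). Intermediates 15, 18, 36 and 39 are chiral and form as racemates; this chirality disappears on aromatization and on O-ethylation in steps 8 and 18. Cyclobutenone 13 is made once (step 6) and used in steps 7 and 17. It enters both steps through the same ring-opened valence isomer, vinylketene 14, which is listed at step 7, where it first arises.

## Route

Step 1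
Reactants: 1 2,4,6-trimethoxybenzaldehyde
Product: 3 2,4,6-trimethoxyphenol, via aryl formate 2 (not isolated)
Conditions: 30% aq H2O2, cat. H2SO4, MeOH, rt
Reagents that add atoms: hydrogen peroxide (OO)
Why: Acid-catalysed Dakin oxidation, in which the three ortho/para methoxy groups make the aryl group migrate to oxygen and the formate is methanolysed in the same flask.

Step 2
Reactants: 3 2,4,6-trimethoxyphenol
Product: 4 2-(benzyloxy)-1,3,5-trimethoxybenzene
Conditions: BnBr, K2CO3, DMF, rt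
Reagents that add atoms: benzyl bromide (BrCc1ccccc1)
Why: Williamson ether synthesis; benzyl marks the one oxygen of ring E that must later be freed for the link to ring D.

Step 3
Reactants: 4 2-(benzyloxy)-1,3,5-trimethoxybenzene
Product: 6 3-(benzyloxy)-2,4,6-trimethoxybenzaldehyde, via iminium chloride 5 (not isolated)
Conditions: POCl3 (1.2 equiv), DMF, 0 °C to rt; then H2O
Reagents that add atoms: N,N-dimethylformamide (CN(C)C=O); water (O)
Why: Vilsmeier–Haack formylation; the two free positions of 4 are equivalent by symmetry and each has two ortho and one para alkoxy group, so a single aldehyde should form.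

Step 4
Reactants: 6 3-(benzyloxy)-2,4,6-trimethoxybenzaldehyde
Product: 7 2-(benzyloxy)-4-(2,2-dibromoethenyl)-1,3,5-trimethoxybenzene
Conditions: CBr4, PPh3, Zn, CH2Cl2, rt; then 6, 0 °C to rt
Reagents that add atoms: carbon tetrabromide (BrC(Br)(Br)Br)
Why: First stage of the Corey–Fuchs homologation (Wittig-type dibromo-olefination), which tolerates 2,6-dialkoxybenzaldehydes; Zn removes the bromine that would otherwise end up as Ph3PBr2.

Step 5
Reactants: 7 2-(benzyloxy)-4-(2,2-dibromoethenyl)-1,3,5-trimethoxybenzene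
Product: 10 [3-(benzyloxy)-2,4,6-trimethoxyphenyl]ethynyl triisopropylsilyl ether, via lithium acetylide 8 (not isolated), via lithium ynolate 9 (not isolated)
Conditions: n-BuLi (2.05 equiv), THF, −78 °C; t-BuOOLi (from t-BuOOH and LiN(SiMe3)2), −78 to 0 °C; TIPSOTf, −78 °C to rt
Reagents that add atoms: tert-butyl hydroperoxide (CC(C)(C)OO); triisopropylsilyl trifluoromethanesulfonate (CC(C)[Si](OS(=O)(=O)C(F)(F)F)(C(C)C)C(C)C)
Why: Second Corey–Fuchs stage (Br–Li exchange, 1,2-shift, deprotonation) gives the acetylide, electrophilic oxygen transfer from lithium tert-butyl peroxide gives the ynolate, and the bulky silyl triflate traps it on oxygen; none of these events occurs at the hindered aryl carbon.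

Step 6
Reactants: 11 ethoxyacetylene
Product: 13 3-ethoxycyclobut-2-en-1-one, via ketene 12 (not isolated)
Conditions: AcCl, Et3N, hexanes–MeCN, 0 °C to rt
Reagents that add atoms: acetyl chloride (CC(Cl)=O)
Why: Ketene–ynol ether (2+2) cycloaddition, in which the nucleophilic terminal carbon of ethoxyacetylene attacks the carbonyl carbon of ketene made by dehydrochlorination of acetyl chloride, giving the 3-alkoxy regiochemistry.

Step 7
Reactants: 10 [3-(benzyloxy)-2,4,6-trimethoxyphenyl]ethynyl triisopropylsilyl ether; 13 3-ethoxycyclobut-2-en-1-one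
Product: 18 2-[3-(benzyloxy)-2,4,6-trimethoxyphenyl]-5-ethoxy-3-[(triisopropylsilyl)oxy]phenol, via vinylketene 14 (not isolated), via vinylcyclobutenone 15 (not isolated), via dienylketene 16 (not isolated), via cyclohexadienone 17 (not isolated)
Conditions: 13 (1.2 equiv), toluene (0.1 M), 110 °C, sealed tube, Ar
Reagents that add atoms: none
Why: Danheiser benzannulation: heat opens 13 by 4π electrocyclic cleavage to vinylketene 14, whose ketene C=C adds to the siloxyalkyne in a (2+2) cycloaddition to give 15, a second 4π opening gives dienylketene 16, and 6π electrocyclization to 17 followed by tautomerization gives the phenol. The closest known reaction type is the thermal benzannulation of cyclobutenones with trialkylsilyloxyalkynes to mono-silylated resorcinols. The (2+2) step forms both new skeletal C–C bonds (ketene carbonyl carbon to the aryl-bearing alkyne carbon, ketene α-carbon to the siloxy carbon), and ring F is then closed by the 6π electrocyclization that rejoins the carbonyl carbon to the CH2 terminus. No stereocentre is retained: the sp3 carbon of 15 becomes aromatic, and the biaryl axis of 18 stops being stereogenic once both ortho oxygens of ring F carry the same group in step 8. The step needs one regiochemistry in the ketene–alkyne union, and the oxygen lone pair of the siloxyalkyne secures it by making the aryl-bearing carbon the nucleophile that attacks the ketene carbonyl carbon, which puts ring E between the new phenol and the siloxy carbon. All four ortho oxygens thus surround an aryl–carbon bond that already exists in 10, and the three oxygens of ring F emerge differentiated as OH, OSi and OEt.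

Step 8
Reactants: 18 2-[3-(benzyloxy)-2,4,6-trimethoxyphenyl]-5-ethoxy-3-[(triisopropylsilyl)oxy]phenol
Product: 20 3-(benzyloxy)-2',4',6'-triethoxy-2,4,6-trimethoxy-1,1'-biphenyl, via resorcinol 19 (not isolated)
Conditions: Bu4NF, THF, 0 °C to rt; then EtI, K2CO3, DMF, 50 °C
Reagents that add atoms: iodoethane (CCI)
Why: Fluoride cleavage of the aryl silyl ether followed by Williamson O-ethylation of both phenols, which makes ring F a symmetric 2,4,6-triethoxyphenyl unit.

Step 9
Reactants: 20 3-(benzyloxy)-2',4',6'-triethoxy-2,4,6-trimethoxy-1,1'-biphenyl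
Product: 21 2',4',6'-triethoxy-2,4,6-trimethoxy-[1,1'-biphenyl]-3-ol
Conditions: H2 (1 atm), 10% Pd/C, EtOAc–EtOH, rt
Reagents that add atoms: none
Why: Hydrogenolysis of the benzyl aryl ether over Pd/C, to which methyl and ethyl aryl ethers and the biaryl are inert.

Step 10
Reactants: 21 2',4',6'-triethoxy-2,4,6-trimethoxy-[1,1'-biphenyl]-3-ol (2.1 equiv); 22 2,6-dichloro-1,4-benzoquinone
Product: 24 2,6-bis[(2',4',6'-triethoxy-2,4,6-trimethoxy-[1,1'-biphenyl]-3-yl)oxy]benzene-1,4-diol, via quinone 23 (not isolated)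
Conditions: Cs2CO3, MeCN, 0 °C to rt, Ar, dark; then aq Na2S2O4, THF, rt
Reagents that add atoms: none
Why: Twofold addition–elimination of the phenoxide at the chlorine-bearing carbons of the haloquinone (vinylogous acyl chloride substitution) forms both ring D–O–ring E bonds, and dithionite reduction in the same flask brings all ring D material to the hydroquinone level.

Step 11
Reactants: 24 2,6-bis[(2',4',6'-triethoxy-2,4,6-trimethoxy-[1,1'-biphenyl]-3-yl)oxy]benzene-1,4-diol
Product: 25 4-methoxy-2,6-bis[(2',4',6'-triethoxy-2,4,6-trimethoxy-[1,1'-biphenyl]-3-yl)oxy]phenol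
Conditions: MeI (1.05 equiv), K2CO3, acetone, rt, Ar
Reagents that add atoms: iodomethane (CI)
Why: Williamson methylation under steric control: the C4 hydroxyl of ring D has two ortho hydrogens, while the C1 hydroxyl sits between two bulky aryloxy groups, so one equivalent of MeI should alkylate only the former.

Step 12
Reactants: 26 4-bromo-2,6-dimethoxyphenol
Product: 27 2-(benzyloxy)-5-bromo-1,3-dimethoxybenzene
Conditions: BnBr, K2CO3, DMF, rt
Reagents that add atoms: benzyl bromide (BrCc1ccccc1)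
Why: Williamson benzylation of the phenol, which keeps the aryl bromide for the ether coupling and marks the oxygen that will later carry ring A.

Step 13
Reactants: 27 2-(benzyloxy)-5-bromo-1,3-dimethoxybenzene; 28 2,6-dimethoxyphenol
Product: 29 2-(benzyloxy)-5-(2,6-dimethoxyphenoxy)-1,3-dimethoxybenzene
Conditions: CuI (10 mol %), picolinic acid (20 mol %), K3PO4, DMSO, 100 °C
Reagents that add atoms: none
Why: Ullmann diaryl ether synthesis with a CuI/picolinic acid catalyst, which suits 2,6-disubstituted phenols and electron-rich aryl bromides; the bromide of 27 has two ortho hydrogens.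

Step 14
Reactants: 29 2-(benzyloxy)-5-(2,6-dimethoxyphenoxy)-1,3-dimethoxybenzene
Product: 31 3-(benzyloxy)-6-(2,6-dimethoxyphenoxy)-2,4-dimethoxybenzaldehyde, via iminium chloride 30 (not isolated)
Conditions: POCl3 (1.1 equiv), DMF, 0 °C to rt; then H2O
Reagents that add atoms: N,N-dimethylformamide (CN(C)C=O); water (O)
Why: Vilsmeier–Haack formylation; the two free positions of ring B are equivalent and lie between two oxygens with a third para, whereas ring C has only the weaker 1,2,3-trioxygenated pattern, so ring B should react alone.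

Step 15
Reactants: 31 3-(benzyloxy)-6-(2,6-dimethoxyphenoxy)-2,4-dimethoxybenzaldehyde
Product: 32 2-(benzyloxy)-4-(2,2-dibromoethenyl)-5-(2,6-dimethoxyphenoxy)-1,3-dimethoxybenzene
Conditions: CBr4, PPh3, Zn, CH2Cl2, rt; then 31, 0 °C to rt
Reagents that add atoms: carbon tetrabromide (BrC(Br)(Br)Br)
Why: Corey–Fuchs dibromo-olefination as in step 4, on an aldehyde with the same two ortho oxygens.

Step 16
Reactants: 32 2-(benzyloxy)-4-(2,2-dibromoethenyl)-5-(2,6-dimethoxyphenoxy)-1,3-dimethoxybenzene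
Product: 35 [3-(benzyloxy)-6-(2,6-dimethoxyphenoxy)-2,4-dimethoxyphenyl]ethynyl triisopropylsilyl ether, via lithium acetylide 33 (not isolated), via lithium ynolate 34 (not isolated)
Conditions: n-BuLi (2.05 equiv), THF, −78 °C; t-BuOOLi (from t-BuOOH and LiN(SiMe3)2), −78 to 0 °C; TIPSOTf, −78 °C to rt
Reagents that add atoms: tert-butyl hydroperoxide (CC(C)(C)OO); triisopropylsilyl trifluoromethanesulfonate (CC(C)[Si](OS(=O)(=O)C(F)(F)F)(C(C)C)C(C)C)
Why: Same sequence as step 5 (Corey–Fuchs acetylide formation, acetylide oxidation to the ynolate, O-silylation); the diaryl ether and benzyl ether are inert to n-BuLi at −78 °C.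

Step 17
Reactants: 35 [3-(benzyloxy)-6-(2,6-dimethoxyphenoxy)-2,4-dimethoxyphenyl]ethynyl triisopropylsilyl ether; 13 3-ethoxycyclobut-2-en-1-one
Product: 39 2-[3-(benzyloxy)-6-(2,6-dimethoxyphenoxy)-2,4-dimethoxyphenyl]-5-ethoxy-3-[(triisopropylsilyl)oxy]phenol, via vinylcyclobutenone 36 (not isolated), via dienylketene 37 (not isolated), via cyclohexadienone 38 (not isolated)
Conditions: 13 (1.2 equiv), toluene (0.1 M), 110 °C, sealed tube, Ar
Reagents that add atoms: none
Why: Danheiser benzannulation as in step 7: 13 again reacts through its ring-opened vinylketene form, and the same siloxyalkyne polarization fixes the regiochemistry of the (2+2) addition, so that ring B' grows on the carbon of ring B between the methoxy and the ring C aryloxy group.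

Step 18
Reactants: 39 2-[3-(benzyloxy)-6-(2,6-dimethoxyphenoxy)-2,4-dimethoxyphenyl]-5-ethoxy-3-[(triisopropylsilyl)oxy]phenol
Product: 41 3-(benzyloxy)-6-(2,6-dimethoxyphenoxy)-2',4',6'-triethoxy-2,4-dimethoxy-1,1'-biphenyl, via resorcinol 40 (not isolated)
Conditions: Bu4NF, THF, 0 °C to rt; then EtI, K2CO3, DMF, 50 °C
Reagents that add atoms: iodoethane (CCI)
Why: Fluoride desilylation and Williamson O-ethylation as in step 8, which makes ring B' symmetric.

Step 19
Reactants: 41 3-(benzyloxy)-6-(2,6-dimethoxyphenoxy)-2',4',6'-triethoxy-2,4-dimethoxy-1,1'-biphenyl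
Product: 42 6-(2,6-dimethoxyphenoxy)-2',4',6'-triethoxy-2,4-dimethoxy-[1,1'-biphenyl]-3-ol
Conditions: H2 (1 atm), 10% Pd/C, EtOAc–EtOH, rt
Reagents that add atoms: none
Why: Hydrogenolysis of the benzyl ether frees the ring B hydroxyl between the two methoxy groups; diaryl ethers are inert.

Step 20
Reactants: 42 6-(2,6-dimethoxyphenoxy)-2',4',6'-triethoxy-2,4-dimethoxy-[1,1'-biphenyl]-3-ol; 43 1-iodo-3,5-dimethoxybenzene
Product: 44 6-(2,6-dimethoxyphenoxy)-3-(3,5-dimethoxyphenoxy)-2',4',6'-triethoxy-2,4-dimethoxy-1,1'-biphenyl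
Conditions: CuI (10 mol %), picolinic acid (20 mol %), K3PO4, DMSO, 90 °C
Reagents that add atoms: none
Why: Ullmann diaryl ether synthesis joining a 2,6-dimethoxy-flanked phenol to an aryl iodide without ortho substituents; ring A is introduced only now because it would have competed in the formylation of step 14.

Step 21
Reactants: 44 6-(2,6-dimethoxyphenoxy)-3-(3,5-dimethoxyphenoxy)-2',4',6'-triethoxy-2,4-dimethoxy-1,1'-biphenyl
Product: 46 {4-[(3-(3,5-dimethoxyphenoxy)-2',4',6'-triethoxy-2,4-dimethoxy-[1,1'-biphenyl]-6-yl)oxy]-3,5-dimethoxyphenyl}boronic acid, via pinacol boronate 45 (not isolated)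
Conditions: B2pin2 (1 equiv), [Ir(OMe)(cod)]2 (2.5 mol %), 4,4'-di-tert-butyl-2,2'-bipyridine (5 mol %), THF, 80 °C; then NaIO4, aq HCl, THF–H2O, rt
Reagents that add atoms: bis(pinacolato)diboron (CC1(C)OB(OC1(C)C)B1OC(C)(C)C(C)(C)O1); water (O)
Why: Sterically controlled iridium-catalysed C–H borylation, since C4–H of ring C is the only aromatic C–H of 44 without an ortho substituent, followed by periodate cleavage of the pinacol ester to the free boronic acid.

Step 22
Reactants: 25 4-methoxy-2,6-bis[(2',4',6'-triethoxy-2,4,6-trimethoxy-[1,1'-biphenyl]-3-yl)oxy]phenol; 46 {4-[(3-(3,5-dimethoxyphenoxy)-2',4',6'-triethoxy-2,4-dimethoxy-[1,1'-biphenyl]-6-yl)oxy]-3,5-dimethoxyphenyl}boronic acid (1.5 equiv)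
Product: 47 fully O-alkylated target (13 methyl and 9 ethyl ethers)
Conditions: Cu(OAc)2 (1 equiv), pyridine, 4 Å molecular sieves, CH2Cl2, O2 (1 atm), rt
Reagents that add atoms: none
Why: Chan–Lam oxidative C–O coupling, which runs at room temperature, accepts 2,6-disubstituted phenols and is served here by a boronic acid with no ortho substituent.

Step 23
Reactants: 47 fully O-alkylated target (13 methyl and 9 ethyl ethers)
Product: 48 CNP0117322.0
Conditions: BBr3 (about 3 equiv per ether), CH2Cl2, −78 °C to rt, Ar; then H2O, 0 °C; work-up and reversed-phase purification under Ar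
Reagents that add atoms: none
Why: Lewis acid cleavage of alkyl aryl ethers by BBr3 (bromide attacks the O-alkyl carbon by SN2), which cannot cleave diaryl ether or biaryl bonds because no SN2 is possible at an aryl carbon.

## Compound list

1 | 2,4,6-trimethoxybenzaldehyde | COc1cc(OC)c(C=O)c(OC)c1 | starting material
2 | 2,4,6-trimethoxyphenyl formate | COc1cc(OC)c(OC=O)c(OC)c1 | intermediate
3 | 2,4,6-trimethoxyphenol | COc1cc(OC)c(O)c(OC)c1 | intermediate
4 | 2-(benzyloxy)-1,3,5-trimethoxybenzene | COc1cc(OC)c(OCc2ccccc2)c(OC)c1 | intermediate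
5 | N-{[3-(benzyloxy)-2,4,6-trimethoxyphenyl]methylidene}-N-methylmethanaminium chloride | C[N+](C)=Cc1c(OC)cc(OC)c(OCc2ccccc2)c1OC.[Cl-] | intermediate
6 | 3-(benzyloxy)-2,4,6-trimethoxybenzaldehyde | O=Cc1c(OC)cc(OC)c(OCc2ccccc2)c1OC | intermediate
7 | 2-(benzyloxy)-4-(2,2-dibromoethenyl)-1,3,5-trimethoxybenzene | BrC(Br)=Cc1c(OC)cc(OC)c(OCc2ccccc2)c1OC | intermediate
8 | {[3-(benzyloxy)-2,4,6-trimethoxyphenyl]ethynyl}lithium | [Li]C#Cc1c(OC)cc(OC)c(OCc2ccccc2)c1OC | intermediate
9 | lithium 2-[3-(benzyloxy)-2,4,6-trimethoxyphenyl]ethynolate | [Li]OC#Cc1c(OC)cc(OC)c(OCc2ccccc2)c1OC | intermediate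
10 | [3-(benzyloxy)-2,4,6-trimethoxyphenyl]ethynyl triisopropylsilyl ether | CC(C)[Si](C(C)C)(C(C)C)OC#Cc1c(OC)cc(OC)c(OCc2ccccc2)c1OC | intermediate
11 | ethoxyacetylene | CCOC#C | starting material
12 | ketene | C=C=O | intermediate
13 | 3-ethoxycyclobut-2-en-1-one | CCOC1=CC(=O)C1 | intermediate
14 | 3-ethoxybuta-1,3-dien-1-one | C=C(OCC)C=C=O | intermediate
15 | 2-[3-(benzyloxy)-2,4,6-trimethoxyphenyl]-4-(1-ethoxyethenyl)-3-[(triisopropylsilyl)oxy]cyclobut-2-en-1-one (racemic) | C=C(OCC)C1C(=O)C(c2c(OC)cc(OC)c(OCc3ccccc3)c2OC)=C1O[Si](C(C)C)(C(C)C)C(C)C | intermediate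
16 | (3E)-2-[3-(benzyloxy)-2,4,6-trimethoxyphenyl]-5-ethoxy-3-[(triisopropylsilyl)oxy]hexa-1,3,5-trien-1-one | C=C(OCC)/C=C(\C(=C=O)c1c(OC)cc(OC)c(OCc2ccccc2)c1OC)O[Si](C(C)C)(C(C)C)C(C)C | intermediate
17 | 2-[3-(benzyloxy)-2,4,6-trimethoxyphenyl]-5-ethoxy-3-[(triisopropylsilyl)oxy]cyclohexa-2,4-dien-1-one | CCOC1=CC(O[Si](C(C)C)(C(C)C)C(C)C)=C(c2c(OC)cc(OC)c(OCc3ccccc3)c2OC)C(=O)C1 | intermediate
18 | 2-[3-(benzyloxy)-2,4,6-trimethoxyphenyl]-5-ethoxy-3-[(triisopropylsilyl)oxy]phenol | CCOc1cc(O)c(-c2c(OC)cc(OC)c(OCc3ccccc3)c2OC)c(O[Si](C(C)C)(C(C)C)C(C)C)c1 | intermediate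
19 | 2-[3-(benzyloxy)-2,4,6-trimethoxyphenyl]-5-ethoxybenzene-1,3-diol | CCOc1cc(O)c(-c2c(OC)cc(OC)c(OCc3ccccc3)c2OC)c(O)c1 | intermediate
20 | 3-(benzyloxy)-2',4',6'-triethoxy-2,4,6-trimethoxy-1,1'-biphenyl | CCOc1cc(OCC)c(-c2c(OC)cc(OC)c(OCc3ccccc3)c2OC)c(OCC)c1 | intermediate
21 | 2',4',6'-triethoxy-2,4,6-trimethoxy-[1,1'-biphenyl]-3-ol | CCOc1cc(OCC)c(-c2c(OC)cc(OC)c(O)c2OC)c(OCC)c1 | intermediate
22 | 2,6-dichloro-1,4-benzoquinone | O=C1C=C(Cl)C(=O)C(Cl)=C1 | starting material
23 | 2,6-bis[(2',4',6'-triethoxy-2,4,6-trimethoxy-[1,1'-biphenyl]-3-yl)oxy]-1,4-benzoquinone | O=C1C=C(Oc2c(OC)cc(OC)c(-c3c(OCC)cc(OCC)cc3OCC)c2OC)C(=O)C(Oc2c(OC)cc(OC)c(-c3c(OCC)cc(OCC)cc3OCC)c2OC)=C1 | intermediate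
24 | 2,6-bis[(2',4',6'-triethoxy-2,4,6-trimethoxy-[1,1'-biphenyl]-3-yl)oxy]benzene-1,4-diol | Oc1cc(Oc2c(OC)cc(OC)c(-c3c(OCC)cc(OCC)cc3OCC)c2OC)c(O)c(Oc2c(OC)cc(OC)c(-c3c(OCC)cc(OCC)cc3OCC)c2OC)c1 | intermediate
25 | 4-methoxy-2,6-bis[(2',4',6'-triethoxy-2,4,6-trimethoxy-[1,1'-biphenyl]-3-yl)oxy]phenol | COc1cc(Oc2c(OC)cc(OC)c(-c3c(OCC)cc(OCC)cc3OCC)c2OC)c(O)c(Oc2c(OC)cc(OC)c(-c3c(OCC)cc(OCC)cc3OCC)c2OC)c1 | intermediate
26 | 4-bromo-2,6-dimethoxyphenol | COc1cc(Br)cc(OC)c1O | starting material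
27 | 2-(benzyloxy)-5-bromo-1,3-dimethoxybenzene | COc1cc(Br)cc(OC)c1OCc1ccccc1 | intermediate
28 | 2,6-dimethoxyphenol | COc1cccc(OC)c1O | starting material
29 | 2-(benzyloxy)-5-(2,6-dimethoxyphenoxy)-1,3-dimethoxybenzene | COc1cc(Oc2c(OC)cccc2OC)cc(OC)c1OCc1ccccc1 | intermediate
30 | N-{[3-(benzyloxy)-6-(2,6-dimethoxyphenoxy)-2,4-dimethoxyphenyl]methylidene}-N-methylmethanaminium chloride | C[N+](C)=Cc1c(OC)c(OCc2ccccc2)c(OC)cc1Oc1c(OC)cccc1OC.[Cl-] | intermediate
31 | 3-(benzyloxy)-6-(2,6-dimethoxyphenoxy)-2,4-dimethoxybenzaldehyde | O=Cc1c(OC)c(OCc2ccccc2)c(OC)cc1Oc1c(OC)cccc1OC | intermediate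
32 | 2-(benzyloxy)-4-(2,2-dibromoethenyl)-5-(2,6-dimethoxyphenoxy)-1,3-dimethoxybenzene | BrC(Br)=Cc1c(OC)c(OCc2ccccc2)c(OC)cc1Oc1c(OC)cccc1OC | intermediate
33 | {[3-(benzyloxy)-6-(2,6-dimethoxyphenoxy)-2,4-dimethoxyphenyl]ethynyl}lithium | [Li]C#Cc1c(OC)c(OCc2ccccc2)c(OC)cc1Oc1c(OC)cccc1OC | intermediate
34 | lithium 2-[3-(benzyloxy)-6-(2,6-dimethoxyphenoxy)-2,4-dimethoxyphenyl]ethynolate | [Li]OC#Cc1c(OC)c(OCc2ccccc2)c(OC)cc1Oc1c(OC)cccc1OC | intermediate
35 | [3-(benzyloxy)-6-(2,6-dimethoxyphenoxy)-2,4-dimethoxyphenyl]ethynyl triisopropylsilyl ether | CC(C)[Si](C(C)C)(C(C)C)OC#Cc1c(OC)c(OCc2ccccc2)c(OC)cc1Oc1c(OC)cccc1OC | intermediate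
36 | 2-[3-(benzyloxy)-6-(2,6-dimethoxyphenoxy)-2,4-dimethoxyphenyl]-4-(1-ethoxyethenyl)-3-[(triisopropylsilyl)oxy]cyclobut-2-en-1-one (racemic) | C=C(OCC)C1C(=O)C(c2c(OC)c(OCc3ccccc3)c(OC)cc2Oc2c(OC)cccc2OC)=C1O[Si](C(C)C)(C(C)C)C(C)C | intermediate
37 | (3E)-2-[3-(benzyloxy)-6-(2,6-dimethoxyphenoxy)-2,4-dimethoxyphenyl]-5-ethoxy-3-[(triisopropylsilyl)oxy]hexa-1,3,5-trien-1-one | C=C(OCC)/C=C(\C(=C=O)c1c(OC)c(OCc2ccccc2)c(OC)cc1Oc1c(OC)cccc1OC)O[Si](C(C)C)(C(C)C)C(C)C | intermediate
38 | 2-[3-(benzyloxy)-6-(2,6-dimethoxyphenoxy)-2,4-dimethoxyphenyl]-5-ethoxy-3-[(triisopropylsilyl)oxy]cyclohexa-2,4-dien-1-one | CCOC1=CC(O[Si](C(C)C)(C(C)C)C(C)C)=C(c2c(OC)c(OCc3ccccc3)c(OC)cc2Oc2c(OC)cccc2OC)C(=O)C1 | intermediate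
39 | 2-[3-(benzyloxy)-6-(2,6-dimethoxyphenoxy)-2,4-dimethoxyphenyl]-5-ethoxy-3-[(triisopropylsilyl)oxy]phenol | CCOc1cc(O)c(-c2c(OC)c(OCc3ccccc3)c(OC)cc2Oc2c(OC)cccc2OC)c(O[Si](C(C)C)(C(C)C)C(C)C)c1 | intermediate
40 | 2-[3-(benzyloxy)-6-(2,6-dimethoxyphenoxy)-2,4-dimethoxyphenyl]-5-ethoxybenzene-1,3-diol | CCOc1cc(O)c(-c2c(OC)c(OCc3ccccc3)c(OC)cc2Oc2c(OC)cccc2OC)c(O)c1 | intermediate
41 | 3-(benzyloxy)-6-(2,6-dimethoxyphenoxy)-2',4',6'-triethoxy-2,4-dimethoxy-1,1'-biphenyl | CCOc1cc(OCC)c(-c2c(OC)c(OCc3ccccc3)c(OC)cc2Oc2c(OC)cccc2OC)c(OCC)c1 | intermediate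
42 | 6-(2,6-dimethoxyphenoxy)-2',4',6'-triethoxy-2,4-dimethoxy-[1,1'-biphenyl]-3-ol | CCOc1cc(OCC)c(-c2c(OC)c(O)c(OC)cc2Oc2c(OC)cccc2OC)c(OCC)c1 | intermediate
43 | 1-iodo-3,5-dimethoxybenzene | COc1cc(I)cc(OC)c1 | starting material
44 | 6-(2,6-dimethoxyphenoxy)-3-(3,5-dimethoxyphenoxy)-2',4',6'-triethoxy-2,4-dimethoxy-1,1'-biphenyl | CCOc1cc(OCC)c(-c2c(OC)c(Oc3cc(OC)cc(OC)c3)c(OC)cc2Oc2c(OC)cccc2OC)c(OCC)c1 | intermediate
45 | 2-{4-[(3-(3,5-dimethoxyphenoxy)-2',4',6'-triethoxy-2,4-dimethoxy-[1,1'-biphenyl]-6-yl)oxy]-3,5-dimethoxyphenyl}-4,4,5,5-tetramethyl-1,3,2-dioxaborolane | CCOc1cc(OCC)c(-c2c(OC)c(Oc3cc(OC)cc(OC)c3)c(OC)cc2Oc2c(OC)cc(B3OC(C)(C)C(C)(C)O3)cc2OC)c(OCC)c1 | intermediate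
46 | {4-[(3-(3,5-dimethoxyphenoxy)-2',4',6'-triethoxy-2,4-dimethoxy-[1,1'-biphenyl]-6-yl)oxy]-3,5-dimethoxyphenyl}boronic acid | CCOc1cc(OCC)c(-c2c(OC)c(Oc3cc(OC)cc(OC)c3)c(OC)cc2Oc2c(OC)cc(B(O)O)cc2OC)c(OCC)c1 | intermediate
47 | fully O-alkylated target: ring D 4-methyl ether carrying two ring E–F units (each tri-O-methyl on E, tri-O-ethyl on F), ring C di-O-methyl, ring B di-O-methyl, ring B' tri-O-ethyl, ring A di-O-methyl | COc1cc(Oc2c(OC)cc(OC)c(-c3c(OCC)cc(OCC)cc3OCC)c2OC)c(Oc2cc(OC)c(Oc3cc(OC)c(Oc4cc(OC)cc(OC)c4)c(OC)c3-c3c(OCC)cc(OCC)cc3OCC)c(OC)c2)c(Oc2c(OC)cc(OC)c(-c3c(OCC)cc(OCC)cc3OCC)c2OC)c1 | intermediate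
48 | CNP0117322.0 | Oc1cc(O)cc(Oc2c(O)cc(Oc3c(O)cc(Oc4c(Oc5c(O)cc(O)c(-c6c(O)cc(O)cc6O)c5O)cc(O)cc4Oc4c(O)cc(O)c(-c5c(O)cc(O)cc5O)c4O)cc3O)c(-c3c(O)cc(O)cc3O)c2O)c1 | target

## Step count and risks

Total step count: 23.
Longest linear sequence: 12 steps (steps 1–5, 7–11, 22, 23 from compound 1; the ring B line, steps 12–23 from compound 26, is equally long).

The three steps most likely to fail:

**Step 7 (key benzannulation).** The ethoxy donor at C3 may slow the ring opening of 13 so much that the siloxyalkyne is lost to desilylation or self-condensation first. The two ortho methoxy groups may also retard the (2+2) addition, so that vinylketene 14 oligomerizes. The fallback replaces ring construction by a biaryl cross-coupling and sets out from 4. N-Bromosuccinimide in MeCN at 0 °C should brominate 4 at its one type of free position to give 2-(benzyloxy)-4-bromo-1,3,5-trimethoxybenzene F1. Purchased 1,3,5-triethoxybenzene is lithiated between two ethoxy groups (n-BuLi, TMEDA, THF, 0 °C) to (2,4,6-triethoxyphenyl)lithium F2. Treating F2 with B(OMe)3 and then aqueous HCl gives (2,4,6-triethoxyphenyl)boronic acid F3. Suzuki–Miyaura coupling of F1 with F3 (Pd(OAc)2, SPhos, K3PO4, toluene–H2O, 100 °C) should give 20, where the fallback comes back to the route, and steps 3 to 8 fall away.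

**Step 10 (quinone bis-etherification).** The very electron-rich phenoxide of 21 may transfer an electron to the quinone instead of adding to it, which would lead to oxidative degradation of ring E. The reaction may also stall after the first substitution because the first aryloxy group deactivates the quinone. The fallback builds ring D by copper catalysis and sets out from 21. Purchased 2,6-dibromo-4-methoxyphenol is benzylated (BnBr, K2CO3, DMF) to 2-(benzyloxy)-1,3-dibromo-5-methoxybenzene F4. Twofold Ullmann coupling of F4 with 21 (CuI, picolinic acid, K3PO4, DMSO, 110 °C) should give 2-(benzyloxy)-5-methoxy-1,3-bis[(2',4',6'-triethoxy-2,4,6-trimethoxy-[1,1'-biphenyl]-3-yl)oxy]benzene F5. Hydrogenolysis of F5 (H2, Pd/C, EtOAc) gives 25, where the fallback comes back to the route; steps 10 and 11 fall away, and the position of the methyl ether is fixed by the purchased phenol.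

**Step 22 (fragment union).** Transmetalation and C–O bond formation at the doubly flanked phenol of 25 may be so slow that protodeboronation, oxidative homocoupling and hydroxylation consume 46 first. The fallback uses an Ullmann coupling of an aryl halide under catalysis by monovalent copper and sets out from 46. Bromodeboronation with CuBr2 (MeOH–H2O, 80 °C) should give 6-(4-bromo-2,6-dimethoxyphenoxy)-3-(3,5-dimethoxyphenoxy)-2',4',6'-triethoxy-2,4-dimethoxy-1,1'-biphenyl F6. Coupling of F6 with 25 (CuI, picolinic acid, K3PO4, DMSO, 110 °C) should give 47, where the fallback comes back to the route.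

Further compounds
F1 | step 7 | 2-(benzyloxy)-4-bromo-1,3,5-trimethoxybenzene | COc1cc(OC)c(OCc2ccccc2)c(OC)c1Br
F2 | step 7 | (2,4,6-triethoxyphenyl)lithium | [Li]c1c(OCC)cc(OCC)cc1OCC
F3 | step 7 | (2,4,6-triethoxyphenyl)boronic acid | CCOc1cc(OCC)c(B(O)O)c(OCC)c1
F4 | step 10 | 2-(benzyloxy)-1,3-dibromo-5-methoxybenzene | COc1cc(Br)c(OCc2ccccc2)c(Br)c1
F5 | step 10 | 2-(benzyloxy)-5-methoxy-1,3-bis[(2',4',6'-triethoxy-2,4,6-trimethoxy-[1,1'-biphenyl]-3-yl)oxy]benzene | COc1cc(Oc2c(OC)cc(OC)c(-c3c(OCC)cc(OCC)cc3OCC)c2OC)c(OCc2ccccc2)c(Oc2c(OC)cc(OC)c(-c3c(OCC)cc(OCC)cc3OCC)c2OC)c1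
F6 | step 22 | 6-(4-bromo-2,6-dimethoxyphenoxy)-3-(3,5-dimethoxyphenoxy)-2',4',6'-triethoxy-2,4-dimethoxy-1,1'-biphenyl | CCOc1cc(OCC)c(-c2c(OC)c(Oc3cc(OC)cc(OC)c3)c(OC)cc2Oc2c(OC)cc(Br)cc2OC)c(OCC)c1
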